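**Plan**

1. The retrosynthesis cuts the lactone C3–CH2 bond (enolate benzylation) and then the lactone C4–CH2 bond (auxiliary-controlled benzylation of a succinate imide). This releases two benzylic bromides, and both trace back to one O-(4-benzyloxy-3-methoxybenzyl) arylacetate made from 5-bromovanillin.
2. The dihydrobenzofuran is cut at C2–C3. Forward, the arylacetate carbon (future C3) becomes a rhodium carbenoid that inserts into the benzylic C2–H of the ether CH2. That C–H lies 1,5 to the carbenoid across C3a, C7a and O1 and is activated by O1 and the electron-rich aryl ring, so the insertion closes the furan ring on the benzene ring.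
3. The open 1,3-diol arm is cut at its CH(OH)–CH(aryl) bond. The same arylacetate, as an acyl oxazolidinone enolate, adds to O-benzylvanillin in an anti aldol; the benzyl-type ether serves there only as phenol protection.
4. Forward order: a three-step trunk; branch B (diazo ester, furan ring, trans alcohol, bromide); branch A (anti aldol, diol, silylene, bromide, succinate alkylation, lactone ring); then union by lactone alkylation, desilylation and hydrogenolysis.
5. Stereochemistry: benzofuran C2 from the chiral dirhodium catalyst and C3 by epimerisation to trans; both diol carbons from the (S)-oxazolidinone aldol; lactone C4 from the (R)-oxazolidinone alkylation; lactone C3 by trans-selective alkylation under substrate control.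

Key step: step 5

Assumption: Rh2(R-PTTL)4 is taken to deliver the 2S-configured cis product (mirror image of the sense accepted for the S-configured catalyst), and the magnesium-chelated Z enolate of the (S)-oxazolidinone imide is taken to react on the face opposite the auxiliary benzyl group; if either sense proves opposite, the antipodal catalyst or auxiliary is used with no other change.

Abbreviations: Bn = benzyl; TBS = tert-butyldimethylsilyl; TBDPS = tert-butyldiphenylsilyl; BMB = 4-(benzyloxy)-3-methoxybenzyl; ArA = 4-(BMB-oxy)-3-methoxy-5-[(4S,5S)-4-(4-benzyloxy-3-methoxyphenyl)-2,2-di-tert-butyl-1,3,2-dioxasilinan-5-yl]phenyl; PTTL = N-phthaloyl-tert-leucinate.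

**Route**

Step 1
Reactants: 1 5-bromovanillin (3-bromo-4-hydroxy-5-methoxybenzaldehyde); 2 4-(benzyloxy)-3-methoxybenzyl alcohol
Product: 3 3-bromo-5-methoxy-4-(BMB-oxy)benzaldehyde
Conditions: PPh3, DIAD, THF, 0 °C to rt
Reagents that add atoms: none
Why: Mitsunobu etherification; the acidic para-formyl phenol of 1 should be alkylated by the activated primary benzylic alcohol 2 under neutral conditions that leave the aldehyde untouched.

Step 2
Reactants: 3 3-bromo-5-methoxy-4-(BMB-oxy)benzaldehyde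
Product: 4 tert-butyl{[3-bromo-5-methoxy-4-(BMB-oxy)benzyl]oxy}dimethylsilane
Conditions: [(Ph3P)CuH]6 (1 mol %), tBuMe2SiH, toluene, rt
Reagents that add atoms: tert-butyldimethylsilane, C[SiH](C)C(C)(C)C
Why: Copper hydride-catalysed hydrosilylation of the aromatic aldehyde should give the silyl ether directly (reduction and protection in one operation) without touching the aryl bromide or the benzyl ethers.

Step 3
Reactants: 4 tert-butyl{[3-bromo-5-methoxy-4-(BMB-oxy)benzyl]oxy}dimethylsilane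
Product: 5 methyl 2-[2-(BMB-oxy)-3-methoxy-5-(TBSO-methyl)phenyl]acetate
Conditions: BrZnCH2CO2Me (1.5 equiv, preformed in THF), Pd(dba)2 (2 mol %), XPhos (4 mol %), THF, 50 °C
Reagents that add atoms: (2-methoxy-2-oxoethyl)zinc bromide, COC(=O)C[Zn]Br
Why: Palladium-catalysed α-arylation of a zinc ester enolate (Reformatsky–Negishi coupling) tolerates the ortho alkoxy group, the silyl ether and the benzyl ethers and should place the acetate carbon ortho to the ether oxygen.

Step 4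
Reactants: 5 methyl 2-[2-(BMB-oxy)-3-methoxy-5-(TBSO-methyl)phenyl]acetate
Product: 6 methyl 2-diazo-2-[2-(BMB-oxy)-3-methoxy-5-(TBSO-methyl)phenyl]acetate
Conditions: 4-acetamidobenzenesulfonyl azide, DBU, MeCN, 0 °C to rt
Reagents that add atoms: 4-acetamidobenzenesulfonyl azide, CC(=O)Nc1ccc(cc1)S(=O)(=O)N=[N+]=[N-]
Why: Regitz diazo transfer to the benzylic ester-activated CH2, the only acidic site, should give the donor/acceptor diazo ester.

Step 5
Reactants: 6 methyl 2-diazo-2-[2-(BMB-oxy)-3-methoxy-5-(TBSO-methyl)phenyl]acetate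
Product: 7 methyl (2S,3R)-2-(4-benzyloxy-3-methoxyphenyl)-7-methoxy-5-(TBSO-methyl)-2,3-dihydrobenzofuran-3-carboxylate (cis)
Conditions: Rh2(R-PTTL)4 (1 mol %), toluene, −78 °C, slow addition of 6
Reagents that add atoms: none
Why: Rh2(R-PTTL)4 should extrude N2 from 6 to give an electrophilic donor/acceptor rhodium carbenoid at the future C3, which inserts through a concerted, asynchronous, hydride-transfer-like three-centre transition state into a C–H bond of the ether CH2 (future C2). The closest known reaction type is the dirhodium tetracarboxylate-catalysed intramolecular C–H insertion of 2-(benzyloxy)aryl diazoacetates to 2-aryl-2,3-dihydrobenzofuran-3-carboxylates. The furan ring is closed by 1,5-insertion, the five-membered transition state running over C3, C3a, C7a, O1 and C2. C2 should be set as S by the chiral carboxylate pocket of the catalyst, which selects one of the two enantiotopic benzylic hydrogens, and C3 should form cis to the aryl group under kinetic control (3R), to be corrected to trans in step 6. The step needs site selectivity for this CH2 over the silyloxymethyl, methoxy and benzyloxy C–H bonds and over carbenoid dimerisation; the 1,5 relationship fixed by the ortho ether, the activation of the C–H bond by O1 and by the electron-rich 4-benzyloxy-3-methoxyphenyl ring, the low temperature and the slow addition should secure it.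

Step 6
Reactants: 7 methyl (2S,3R)-2-(4-benzyloxy-3-methoxyphenyl)-7-methoxy-5-(TBSO-methyl)-2,3-dihydrobenzofuran-3-carboxylate (cis)
Product: 9 [(2S,3R)-2-(4-benzyloxy-3-methoxyphenyl)-7-methoxy-5-(TBSO-methyl)-2,3-dihydrobenzofuran-3-yl]methanol (trans), via trans ester 8 (not isolated)
Conditions: NaOMe (0.3 equiv), MeOH/THF, rt; then LiBH4, 0 °C to rt
Reagents that add atoms: none
Why: Base-mediated epimerisation followed by ester reduction; methoxide should equilibrate the ester-bearing C3 by enolisation to the thermodynamically preferred trans isomer without touching C2 (no acidic hydrogen there), and borohydride then gives the primary alcohol with C3 fixed as in the target.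

Step 7
Reactants: 9 [(2S,3R)-2-(4-benzyloxy-3-methoxyphenyl)-7-methoxy-5-(TBSO-methyl)-2,3-dihydrobenzofuran-3-yl]methanol
Product: 10 (2S,3R)-2-(4-benzyloxy-3-methoxyphenyl)-7-methoxy-3-(TBDPSO-methyl)-5-(TBSO-methyl)-2,3-dihydrobenzofuran
Conditions: TBDPSCl, imidazole, DMF, rt
Reagents that add atoms: tert-butyldiphenylsilyl chloride, CC(C)(C)[Si](Cl)(c1ccccc1)c1ccccc1
Why: Standard silylation of the primary alcohol with a hindered group that should be inert to the next step and to the enolate alkylation.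

Step 8
Reactants: 10 (2S,3R)-2-(4-benzyloxy-3-methoxyphenyl)-7-methoxy-3-(TBDPSO-methyl)-5-(TBSO-methyl)-2,3-dihydrobenzofuran
Product: 11 (2S,3R)-5-(bromomethyl)-2-(4-benzyloxy-3-methoxyphenyl)-7-methoxy-3-(TBDPSO-methyl)-2,3-dihydrobenzofuran
Conditions: Ph3PBr2, CH2Cl2, 0 °C to rt
Reagents that add atoms: dibromotriphenylphosphorane, BrP(Br)(c1ccccc1)(c1ccccc1)c1ccccc1
Why: Direct conversion of a silyl ether into a bromide with triphenylphosphine dibromide (O-phosphonium formation, loss of the silyl bromide, SN2 by bromide); the electron-rich benzylic TBS ether should react while the hindered neopentyl-type TBDPS ether stays.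

Step 9
Reactants: 5 methyl 2-[2-(BMB-oxy)-3-methoxy-5-(TBSO-methyl)phenyl]acetate
Product: 12 2-[2-(BMB-oxy)-3-methoxy-5-(TBSO-methyl)phenyl]acetic acid
Conditions: LiOH·H2O, THF/MeOH/H2O, rt; then 1 M HCl to pH 4, 0 °C
Reagents that add atoms: lithium hydroxide (supplies the oxygen of the acid OH), [Li+].[OH-]
Why: Saponification of the unhindered methyl ester; the silyl ether and the benzyl-type ethers are stable to LiOH.

Step 10
Reactants: 12 2-[2-(BMB-oxy)-3-methoxy-5-(TBSO-methyl)phenyl]acetic acid; 13 (S)-4-benzyl-2-oxazolidinone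
Product: 15 (S)-4-benzyl-3-{2-[2-(BMB-oxy)-3-methoxy-5-(TBSO-methyl)phenyl]acetyl}oxazolidin-2-one, via mixed pivalic anhydride 14 (not isolated)
Conditions: PivCl, Et3N, THF, −20 °C; then 13, LiCl, rt
Reagents that add atoms: pivaloyl chloride (its atoms stay only in 14 and leave as pivalic acid), CC(C)(C)C(Cl)=O
Why: One-pot mixed-anhydride N-acylation of the oxazolidinone should install the chiral auxiliary without a strong base.

Step 11
Reactants: 15 (S)-4-benzyl-3-{2-[2-(BMB-oxy)-3-methoxy-5-(TBSO-methyl)phenyl]acetyl}oxazolidin-2-one; 16 4-(benzyloxy)-3-methoxybenzaldehyde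
Product: 18 (S)-4-benzyl-3-{(2R,3S)-3-(4-benzyloxy-3-methoxyphenyl)-3-hydroxy-2-[2-(BMB-oxy)-3-methoxy-5-(TBSO-methyl)phenyl]propanoyl}oxazolidin-2-one (anti), via trimethylsilyl ether 17 (not isolated)
Conditions: MgCl2 (20 mol %), Et3N, TMSCl, EtOAc, rt; then citric acid (cat.), MeOH, rt
Reagents that add atoms: chlorotrimethylsilane (its atoms stay only in 17 and leave as methoxytrimethylsilane), C[Si](C)(C)Cl
Why: Magnesium halide-catalysed anti-selective aldol addition of an N-acyloxazolidinone to a non-enolisable aromatic aldehyde; the chelated Z enolate formed by soft enolisation should react through a boat transition state on the face opposite the auxiliary benzyl group, setting the α-carbon as R and the carbinol carbon as S, while silylation of the aldolate drives turnover and blocks retro-aldol.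

Step 12
Reactants: 18 (S)-4-benzyl-3-{(2R,3S)-3-(4-benzyloxy-3-methoxyphenyl)-3-hydroxy-2-[2-(BMB-oxy)-3-methoxy-5-(TBSO-methyl)phenyl]propanoyl}oxazolidin-2-one
Product: 19 (1S,2S)-1-(4-benzyloxy-3-methoxyphenyl)-2-[2-(BMB-oxy)-3-methoxy-5-(TBSO-methyl)phenyl]propane-1,3-diol
Conditions: LiBH4, MeOH (1 equiv), THF, 0 °C
Reagents that add atoms: none
Why: Reductive cleavage of the acyl oxazolidinone with LiBH4 should give the 1,3-diol with both stereocentres unchanged and return the auxiliary.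

Step 13
Reactants: 19 (1S,2S)-1-(4-benzyloxy-3-methoxyphenyl)-2-[2-(BMB-oxy)-3-methoxy-5-(TBSO-methyl)phenyl]propane-1,3-diol
Product: 20 (4S,5S)-4-(4-benzyloxy-3-methoxyphenyl)-2,2-di-tert-butyl-5-[2-(BMB-oxy)-3-methoxy-5-(TBSO-methyl)phenyl]-1,3,2-dioxasilinane
Conditions: tBu2Si(OTf)2, 2,6-lutidine, CH2Cl2, 0 °C
Reagents that add atoms: di-tert-butylsilyl bis(trifluoromethanesulfonate), CC(C)(C)[Si](OS(=O)(=O)C(F)(F)F)(OS(=O)(=O)C(F)(F)F)C(C)(C)C
Why: Silylene protection of a 1,3-diol; the six-membered di-tert-butylsilylene should withstand base, hydride and mild acid and fall to fluoride at the end.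

Step 14
Reactants: 20 (4S,5S)-4-(4-benzyloxy-3-methoxyphenyl)-2,2-di-tert-butyl-5-[2-(BMB-oxy)-3-methoxy-5-(TBSO-methyl)phenyl]-1,3,2-dioxasilinane
Product: 21 (4S,5S)-5-[5-(bromomethyl)-2-(BMB-oxy)-3-methoxyphenyl]-4-(4-benzyloxy-3-methoxyphenyl)-2,2-di-tert-butyl-1,3,2-dioxasilinane
Conditions: Ph3PBr2, CH2Cl2, 0 °C
Reagents that add atoms: dibromotriphenylphosphorane, BrP(Br)(c1ccccc1)(c1ccccc1)c1ccccc1
Why: Direct silyl ether to bromide conversion with triphenylphosphine dibromide, as in step 8; the unhindered electron-rich benzylic TBS ether should react well before the hindered silylene.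

Step 15
Reactants: 22 4-tert-butoxy-4-oxobutanoic acid (mono-tert-butyl succinate); 23 (R)-4-benzyl-2-oxazolidinone
Product: 25 tert-butyl 4-[(R)-4-benzyl-2-oxooxazolidin-3-yl]-4-oxobutanoate, via mixed pivalic anhydride 24 (not isolated)
Conditions: PivCl, Et3N, THF, −20 °C; then 23, LiCl, rt
Reagents that add atoms: pivaloyl chloride (its atoms stay only in 24 and leave as pivalic acid), CC(C)(C)C(Cl)=O
Why: Mixed-anhydride N-acylation of the oxazolidinone, as in step 10, should give the succinate imide.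

Step 16
Reactants: 25 tert-butyl 4-[(R)-4-benzyl-2-oxooxazolidin-3-yl]-4-oxobutanoate; 21 (4S,5S)-5-[5-(bromomethyl)-2-(BMB-oxy)-3-methoxyphenyl]-4-(4-benzyloxy-3-methoxyphenyl)-2,2-di-tert-butyl-1,3,2-dioxasilinane
Product: 26 tert-butyl (3R)-3-(ArA-methyl)-4-[(R)-4-benzyl-2-oxooxazolidin-3-yl]-4-oxobutanoate
Conditions: NaHMDS, THF, −78 °C; then 21, −78 to −30 °C
Reagents that add atoms: none
Why: Evans asymmetric alkylation; the chelated sodium Z enolate forms at the imide α-CH2 (more acidic than the ester α-CH2) and should be benzylated on the face opposite the auxiliary benzyl group, setting the future lactone C4 as R.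

Step 17
Reactants: 26 tert-butyl (3R)-3-(ArA-methyl)-4-[(R)-4-benzyl-2-oxooxazolidin-3-yl]-4-oxobutanoate
Product: 28 (4R)-4-(ArA-methyl)oxolan-2-one, via hydroxy tert-butyl ester 27 (not isolated)
Conditions: LiBH4, MeOH (1 equiv), THF, 0 °C; aqueous work-up; then CSA (10 mol %), toluene, 45 °C
Reagents that add atoms: none
Why: Chemoselective LiBH4 reduction of the imide beside the tert-butyl ester releases the auxiliary, and the γ-hydroxy ester should then lactonise under mild acid catalysis to the β-benzyl butyrolactone.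

Step 18
Reactants: 28 (4R)-4-(ArA-methyl)oxolan-2-one; 11 (2S,3R)-5-(bromomethyl)-2-(4-benzyloxy-3-methoxyphenyl)-7-methoxy-3-(TBDPSO-methyl)-2,3-dihydrobenzofuran
Product: 29 (3R,4R)-4-(ArA-methyl)-3-{[(2S,3R)-2-(4-benzyloxy-3-methoxyphenyl)-7-methoxy-3-(TBDPSO-methyl)-2,3-dihydrobenzofuran-5-yl]methyl}oxolan-2-one
Conditions: LiHMDS, THF, −78 °C; then 11, DMPU, −78 to −40 °C
Reagents that add atoms: none
Why: Lactone enolate alkylation; the electrophile should approach the five-membered lithium enolate anti to the C4 substituent, giving the trans 3,4-disubstituted lactone with C3 as R.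

Step 19
Reactants: 29 (3R,4R)-4-(ArA-methyl)-3-{[(2S,3R)-2-(4-benzyloxy-3-methoxyphenyl)-7-methoxy-3-(TBDPSO-methyl)-2,3-dihydrobenzofuran-5-yl]methyl}oxolan-2-one
Product: 30 (3R,4R)-3-{[(2S,3R)-2-(4-benzyloxy-3-methoxyphenyl)-3-(hydroxymethyl)-7-methoxy-2,3-dihydrobenzofuran-5-yl]methyl}-4-{4-(BMB-oxy)-3-[(1S,2S)-1-(4-benzyloxy-3-methoxyphenyl)-1,3-dihydroxypropan-2-yl]-5-methoxybenzyl}oxolan-2-one
Conditions: TBAF, AcOH (1:1), THF, rt
Reagents that add atoms: none
Why: Buffered fluoride desilylation should cleave the silylene and the TBDPS ether while the lactone, the benzyl ethers and the benzylic C–O bonds stay intact.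

Step 20
Reactants: 30 (3R,4R)-3-{[(2S,3R)-2-(4-benzyloxy-3-methoxyphenyl)-3-(hydroxymethyl)-7-methoxy-2,3-dihydrobenzofuran-5-yl]methyl}-4-{4-(BMB-oxy)-3-[(1S,2S)-1-(4-benzyloxy-3-methoxyphenyl)-1,3-dihydroxypropan-2-yl]-5-methoxybenzyl}oxolan-2-one
Product: 31 (3R,4R)-4-{3-[(1S,2S)-1,3-dihydroxy-1-(4-hydroxy-3-methoxyphenyl)propan-2-yl]-4-hydroxy-5-methoxybenzyl}-3-{[(2S,3R)-2-(4-hydroxy-3-methoxyphenyl)-3-(hydroxymethyl)-7-methoxy-2,3-dihydrobenzofuran-5-yl]methyl}oxolan-2-one (target)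
Conditions: H2 (1 atm), 10% Pd/C, EtOAc/EtOH, rt, monitored closely
Reagents that add atoms: none
Why: Neutral catalytic hydrogenolysis should remove the two phenolic benzyl ethers and the BMB ether (as toluene and 2-methoxy-4-methylphenol) much faster than it attacks the benzylic alcohol or the dihydrobenzofuran C2–O bond.

**Compound list**

1 | 5-bromovanillin | O=Cc1cc(Br)c(O)c(OC)c1 | starting material
2 | 4-(benzyloxy)-3-methoxybenzyl alcohol | OCc1ccc(OCc2ccccc2)c(OC)c1 | starting material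
3 | 3-bromo-5-methoxy-4-(BMB-oxy)benzaldehyde | O=Cc1cc(Br)c(OCc2ccc(OCc3ccccc3)c(OC)c2)c(OC)c1 | intermediate
4 | TBS ether of 3-bromo-5-methoxy-4-(BMB-oxy)benzyl alcohol | CC(C)(C)[Si](C)(C)OCc1cc(Br)c(OCc2ccc(OCc3ccccc3)c(OC)c2)c(OC)c1 | intermediate
5 | methyl 2-[2-(BMB-oxy)-3-methoxy-5-(TBSO-methyl)phenyl]acetate | COC(=O)Cc1cc(CO[Si](C)(C)C(C)(C)C)cc(OC)c1OCc1ccc(OCc2ccccc2)c(OC)c1 | intermediate
6 | methyl 2-diazo-2-[2-(BMB-oxy)-3-methoxy-5-(TBSO-methyl)phenyl]acetate | COC(=O)C(=[N+]=[N-])c1cc(CO[Si](C)(C)C(C)(C)C)cc(OC)c1OCc1ccc(OCc2ccccc2)c(OC)c1 | intermediate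
7 | methyl (2S,3R)-cis-2-(4-benzyloxy-3-methoxyphenyl)-7-methoxy-5-(TBSO-methyl)-2,3-dihydrobenzofuran-3-carboxylate | CC(C)(C)[Si](C)(C)OCc1cc(OC)c2c(c1)[C@@H](C(=O)OC)[C@@H](c1ccc(OCc3ccccc3)c(OC)c1)O2 | intermediate
8 | methyl (2S,3S)-trans-2-(4-benzyloxy-3-methoxyphenyl)-7-methoxy-5-(TBSO-methyl)-2,3-dihydrobenzofuran-3-carboxylate (not isolated) | CC(C)(C)[Si](C)(C)OCc1cc(OC)c2c(c1)[C@H](C(=O)OC)[C@@H](c1ccc(OCc3ccccc3)c(OC)c1)O2 | intermediate
9 | [(2S,3R)-trans-2-(4-benzyloxy-3-methoxyphenyl)-7-methoxy-5-(TBSO-methyl)-2,3-dihydrobenzofuran-3-yl]methanol | CC(C)(C)[Si](C)(C)OCc1cc(OC)c2c(c1)[C@H](CO)[C@@H](c1ccc(OCc3ccccc3)c(OC)c1)O2 | intermediate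
10 | (2S,3R)-2-(4-benzyloxy-3-methoxyphenyl)-7-methoxy-3-(TBDPSO-methyl)-5-(TBSO-methyl)-2,3-dihydrobenzofuran | CC(C)(C)[Si](C)(C)OCc1cc(OC)c2c(c1)[C@H](CO[Si](c1ccccc1)(c1ccccc1)C(C)(C)C)[C@@H](c1ccc(OCc3ccccc3)c(OC)c1)O2 | intermediate
11 | (2S,3R)-5-(bromomethyl)-2-(4-benzyloxy-3-methoxyphenyl)-7-methoxy-3-(TBDPSO-methyl)-2,3-dihydrobenzofuran | BrCc1cc(OC)c2c(c1)[C@H](CO[Si](c1ccccc1)(c1ccccc1)C(C)(C)C)[C@@H](c1ccc(OCc3ccccc3)c(OC)c1)O2 | intermediate
12 | 2-[2-(BMB-oxy)-3-methoxy-5-(TBSO-methyl)phenyl]acetic acid | OC(=O)Cc1cc(CO[Si](C)(C)C(C)(C)C)cc(OC)c1OCc1ccc(OCc2ccccc2)c(OC)c1 | intermediate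
13 | (S)-4-benzyl-2-oxazolidinone | O=C1N[C@@H](Cc2ccccc2)CO1 | starting material
14 | mixed anhydride of 12 with pivalic acid (not isolated) | CC(C)(C)C(=O)OC(=O)Cc1cc(CO[Si](C)(C)C(C)(C)C)cc(OC)c1OCc1ccc(OCc2ccccc2)c(OC)c1 | intermediate
15 | (S)-4-benzyl-3-{2-[2-(BMB-oxy)-3-methoxy-5-(TBSO-methyl)phenyl]acetyl}oxazolidin-2-one | O=C(Cc1cc(CO[Si](C)(C)C(C)(C)C)cc(OC)c1OCc1ccc(OCc2ccccc2)c(OC)c1)N1C(=O)OC[C@@H]1Cc1ccccc1 | intermediate
16 | 4-(benzyloxy)-3-methoxybenzaldehyde | O=Cc1ccc(OCc2ccccc2)c(OC)c1 | starting material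
17 | O-trimethylsilyl ether of 18 (not isolated) | COc1cc([C@@H](O[Si](C)(C)C)[C@H](C(=O)N2C(=O)OC[C@@H]2Cc2ccccc2)c2cc(CO[Si](C)(C)C(C)(C)C)cc(OC)c2OCc2ccc(OCc3ccccc3)c(OC)c2)ccc1OCc1ccccc1 | intermediate
18 | (S)-4-benzyl-3-{(2R,3S)-3-(4-benzyloxy-3-methoxyphenyl)-3-hydroxy-2-[2-(BMB-oxy)-3-methoxy-5-(TBSO-methyl)phenyl]propanoyl}oxazolidin-2-one (anti aldol) | COc1cc([C@@H](O)[C@H](C(=O)N2C(=O)OC[C@@H]2Cc2ccccc2)c2cc(CO[Si](C)(C)C(C)(C)C)cc(OC)c2OCc2ccc(OCc3ccccc3)c(OC)c2)ccc1OCc1ccccc1 | intermediate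
19 | (1S,2S)-1-(4-benzyloxy-3-methoxyphenyl)-2-[2-(BMB-oxy)-3-methoxy-5-(TBSO-methyl)phenyl]propane-1,3-diol | COc1cc([C@@H](O)[C@H](CO)c2cc(CO[Si](C)(C)C(C)(C)C)cc(OC)c2OCc2ccc(OCc3ccccc3)c(OC)c2)ccc1OCc1ccccc1 | intermediate
20 | (4S,5S)-4-(4-benzyloxy-3-methoxyphenyl)-2,2-di-tert-butyl-5-[2-(BMB-oxy)-3-methoxy-5-(TBSO-methyl)phenyl]-1,3,2-dioxasilinane | COc1cc([C@@H](O2)[C@H](CO[Si]2(C(C)(C)C)C(C)(C)C)c2cc(CO[Si](C)(C)C(C)(C)C)cc(OC)c2OCc2ccc(OCc3ccccc3)c(OC)c2)ccc1OCc1ccccc1 | intermediate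
21 | (4S,5S)-5-[5-(bromomethyl)-2-(BMB-oxy)-3-methoxyphenyl]-4-(4-benzyloxy-3-methoxyphenyl)-2,2-di-tert-butyl-1,3,2-dioxasilinane | COc1cc([C@@H](O2)[C@H](CO[Si]2(C(C)(C)C)C(C)(C)C)c2cc(CBr)cc(OC)c2OCc2ccc(OCc3ccccc3)c(OC)c2)ccc1OCc1ccccc1 | intermediate
22 | 4-tert-butoxy-4-oxobutanoic acid | CC(C)(C)OC(=O)CCC(=O)O | starting material
23 | (R)-4-benzyl-2-oxazolidinone | O=C1N[C@H](Cc2ccccc2)CO1 | starting material
24 | mixed anhydride of 22 with pivalic acid (not isolated) | CC(C)(C)OC(=O)CCC(=O)OC(=O)C(C)(C)C | intermediate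
25 | tert-butyl 4-[(R)-4-benzyl-2-oxooxazolidin-3-yl]-4-oxobutanoate | CC(C)(C)OC(=O)CCC(=O)N1C(=O)OC[C@H]1Cc1ccccc1 | intermediate
26 | tert-butyl (3R)-3-(ArA-methyl)-4-[(R)-4-benzyl-2-oxooxazolidin-3-yl]-4-oxobutanoate | COc1cc([C@@H](O2)[C@H](CO[Si]2(C(C)(C)C)C(C)(C)C)c2cc(C[C@H](CC(=O)OC(C)(C)C)C(=O)N3C(=O)OC[C@H]3Cc3ccccc3)cc(OC)c2OCc2ccc(OCc3ccccc3)c(OC)c2)ccc1OCc1ccccc1 | intermediate
27 | tert-butyl (3R)-4-ArA-3-(hydroxymethyl)butanoate (not isolated) | COc1cc([C@@H](O2)[C@H](CO[Si]2(C(C)(C)C)C(C)(C)C)c2cc(C[C@H](CC(=O)OC(C)(C)C)CO)cc(OC)c2OCc2ccc(OCc3ccccc3)c(OC)c2)ccc1OCc1ccccc1 | intermediate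
28 | (4R)-4-(ArA-methyl)oxolan-2-one | COc1cc([C@@H](O2)[C@H](CO[Si]2(C(C)(C)C)C(C)(C)C)c2cc(C[C@H]3COC(=O)C3)cc(OC)c2OCc2ccc(OCc3ccccc3)c(OC)c2)ccc1OCc1ccccc1 | intermediate
29 | fully protected (3R,4R)-trans-dibenzyl lactone (silylene, TBDPS ether, two Bn ethers, BMB ether) | COc1cc([C@@H](O2)[C@H](CO[Si]2(C(C)(C)C)C(C)(C)C)c2cc(C[C@H]3COC(=O)[C@@H]3Cc3cc(OC)c4c(c3)[C@H](CO[Si](c3ccccc3)(c3ccccc3)C(C)(C)C)[C@@H](c3ccc(OCc5ccccc5)c(OC)c3)O4)cc(OC)c2OCc2ccc(OCc3ccccc3)c(OC)c2)ccc1OCc1ccccc1 | intermediate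
30 | triol with two Bn ethers and the BMB ether still in place | COc1cc([C@@H](O)[C@H](CO)c2cc(C[C@H]3COC(=O)[C@@H]3Cc3cc(OC)c4c(c3)[C@H](CO)[C@@H](c3ccc(OCc5ccccc5)c(OC)c3)O4)cc(OC)c2OCc2ccc(OCc3ccccc3)c(OC)c2)ccc1OCc1ccccc1 | intermediate
31 | CNP0199264.2 | COc1cc([C@@H](O)[C@H](CO)c2cc(C[C@H]3COC(=O)[C@@H]3Cc3cc(OC)c4c(c3)[C@H](CO)[C@@H](c3ccc(O)c(OC)c3)O4)cc(OC)c2O)ccc1O | target

**Step count and risks**

Total step count: 20. Longest linear sequence: 14 steps (1–3, 9–14, 16–20).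

Step 5. The insertion may proceed with poor enantio- or cis/trans selectivity on this ether flanked by a methoxy group, and the carbenoid may dimerise or attack the electron-rich arene. The fallback closes the ring through O1–C2 instead of C2–C3 and sets out from 15. A boron aldol (Bu2BOTf, iPr2NEt, CH2Cl2, −78 to 0 °C, then 16) should give the syn adduct (S)-4-benzyl-3-[(2S,3S)-aldol] imide F1, whose α-carbon has the configuration needed for C3 because the non-chelated boron Z enolate reacts on the face opposite to that used by the magnesium chelate. Hydrogenolysis (H2, Pd/C, EtOAc) should free both phenols to give the bis-phenol F2. Catalytic CSA in CH2Cl2 at 0 °C should ionise the para-hydroxybenzylic alcohol, and the ortho phenol should close the ring trans to the acyl group, giving the trans dihydrobenzofuran imide F3. Benzylation (BnBr, K2CO3, acetone) should re-protect the phenol to give the benzyl ether F4, and LiBH4 (THF, MeOH, 0 °C) should cleave the auxiliary and return to the route at 9.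

Step 11. The anti selectivity or the facial control may erode with the ortho-substituted arylacetyl imide, and retro-aldol may occur during desilylation. The fallback sets out from 12 and 16 and replaces the aldol by alkene construction and stereospecific hydroboration. A Perkin condensation (Ac2O, Et3N, 110 °C) should give the (E)-2,3-diarylacrylic acid F5 with the two aryl groups cis. Reduction through the mixed carbonate (isobutyl chloroformate, N-methylmorpholine, THF, −15 °C; then NaBH4, H2O) should give the (E)-allylic alcohol F6. Hydroboration with monoisopinocampheylborane (THF, −25 °C; then NaOH, H2O2) should place boron on the less substituted benzylic carbon and add H and OH syn, which for this alkene geometry gives the anti 1,3-diol; the isopinocampheyl group is relied on for the absolute sense, and the route is rejoined at 19.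

Step 14. The bromophosphonium reagent may also attack the silylene or the electron-rich BMB aryl ether, and the benzylic bromide may ionise. The fallback sets out from 20 and separates deprotection from activation. PPTS in EtOH at 40 °C should cleave only the primary TBS ether to give the benzylic alcohol F7, and an Appel reaction (CBr4, PPh3, CH2Cl2, 0 °C) should then return to the route at 21.

**Further compounds**

F1 | step 5 | (S)-4-benzyl-3-{(2S,3S)-3-(4-benzyloxy-3-methoxyphenyl)-3-hydroxy-2-[2-(BMB-oxy)-3-methoxy-5-(TBSO-methyl)phenyl]propanoyl}oxazolidin-2-one (syn aldol) | COc1cc([C@@H](O)[C@@H](C(=O)N2C(=O)OC[C@@H]2Cc2ccccc2)c2cc(CO[Si](C)(C)C(C)(C)C)cc(OC)c2OCc2ccc(OCc3ccccc3)c(OC)c2)ccc1OCc1ccccc1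
F2 | step 5 | (S)-4-benzyl-3-{(2S,3S)-3-hydroxy-3-(4-hydroxy-3-methoxyphenyl)-2-[2-hydroxy-3-methoxy-5-(TBSO-methyl)phenyl]propanoyl}oxazolidin-2-one | COc1cc([C@@H](O)[C@@H](C(=O)N2C(=O)OC[C@@H]2Cc2ccccc2)c2cc(CO[Si](C)(C)C(C)(C)C)cc(OC)c2O)ccc1O
F3 | step 5 | (S)-4-benzyl-3-{[(2S,3S)-trans-2-(4-hydroxy-3-methoxyphenyl)-7-methoxy-5-(TBSO-methyl)-2,3-dihydrobenzofuran-3-yl]carbonyl}oxazolidin-2-one | CC(C)(C)[Si](C)(C)OCc1cc(OC)c2c(c1)[C@H](C(=O)N1C(=O)OC[C@@H]1Cc1ccccc1)[C@@H](c1ccc(O)c(OC)c1)O2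
F4 | step 5 | (S)-4-benzyl-3-{[(2S,3S)-trans-2-(4-benzyloxy-3-methoxyphenyl)-7-methoxy-5-(TBSO-methyl)-2,3-dihydrobenzofuran-3-yl]carbonyl}oxazolidin-2-one | CC(C)(C)[Si](C)(C)OCc1cc(OC)c2c(c1)[C@H](C(=O)N1C(=O)OC[C@@H]1Cc1ccccc1)[C@@H](c1ccc(OCc3ccccc3)c(OC)c1)O2
F5 | step 11 | (E)-3-(4-benzyloxy-3-methoxyphenyl)-2-[2-(BMB-oxy)-3-methoxy-5-(TBSO-methyl)phenyl]acrylic acid | OC(=O)/C(=C/c1ccc(OCc2ccccc2)c(OC)c1)c1cc(CO[Si](C)(C)C(C)(C)C)cc(OC)c1OCc1ccc(OCc2ccccc2)c(OC)c1
F6 | step 11 | (E)-3-(4-benzyloxy-3-methoxyphenyl)-2-[2-(BMB-oxy)-3-methoxy-5-(TBSO-methyl)phenyl]prop-2-en-1-ol | OC/C(=C/c1ccc(OCc2ccccc2)c(OC)c1)c1cc(CO[Si](C)(C)C(C)(C)C)cc(OC)c1OCc1ccc(OCc2ccccc2)c(OC)c1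
F7 | step 14 | {4-(BMB-oxy)-3-[(4S,5S)-4-(4-benzyloxy-3-methoxyphenyl)-2,2-di-tert-butyl-1,3,2-dioxasilinan-5-yl]-5-methoxyphenyl}methanol | COc1cc([C@@H](O2)[C@H](CO[Si]2(C(C)(C)C)C(C)(C)C)c2cc(CO)cc(OC)c2OCc2ccc(OCc3ccccc3)c(OC)c2)ccc1OCc1ccccc1
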